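Locants: C1 = quaternary carbon bearing C15H2OAc; C2–C5 = rest of ring A (C3 OAc, C4 OH, C5 CMe2); C6 = quaternary apex; C7 = CH2; C8, C9, C10 = cyclopropane (C9 on C1, C10 bears CH3); C11 = CHOAc.
Cuts, in retrosynthetic order: the three acetates and the O4 protecting group; C9–C10 together with C11–O (cyclopropylcarbinyl back to homoallyl, meaning an exo-C9 sulfonate plus C10=C11); C1–C6 and C8–C9 in one [4+2]; then C1–C9 (formylation), C1=C2 (cross-metathesis), C3–C4 (allylboration) and C5–C6 (aldol).
Enabling feature: C1 and C6–C11 form a nortricyclene cage. With C9–C10 opened it is a bicyclo[2.2.1]hept-2-ene whose bridgehead C6 carries the chain C5–C4–C3–C2 back to the neighbouring carbon C1. Ring A, the C1–C6 bond between two quaternary carbons and the norbornene are therefore the retron of one intramolecular Diels–Alder reaction between a 1,3-disubstituted cyclopentadiene (C6=C11–C10=C8, C7H2) and the alkene C1=C9. C15 and O3 stand 1,3-cis on ring A, so they can be tied as a γ-lactone during that step.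
Forward: the masked cyclopentadiene ring is bought as 2; C5, C4, C3, C2, C1/C15 and C9 are joined in this order; the γ-lactone closes; ring A and the norbornene form together (step 11); the cyclopropane closes (step 12); the lactone is opened, the acetates are added and O4 is freed.
Stereochemistry: C4 and C3 come from a reagent-controlled anti allylboration (terpene groups from (+)-α-pinene); C1 from C3 through the lactone; C9 from the Z alkene; C6 and C8 from the carbonyl-exo approach; C10 and C11 from backside π participation and capture of water on the face syn to C7.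

Key step: step 11

Remark 1: C6 is a stereocentre only in 3–5, 8, 9, 11–14, 16 and 17. It is formed racemic, the epimers are carried together, and the centre becomes sp2 in step 10, so it is left undefined in names and SMILES.
Remark 2: 16 is drawn as its hydroxymethylene tautomer. 18 is drawn as the reactive member of a set of cyclopentadiene tautomers that interconvert by 1,5-hydrogen shift.
Remark 3: (−)-Ipc2BH is treated as a stock reagent made from (+)-α-pinene and BH3·SMe2, and its preparation is not counted. "R6" below means the 3-methyl-1-(triethylsilyloxy)cyclopent-2-en-1-yl group.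

Step 1
Reactants: 1 methyl isobutyrate; 2 3-methylcyclopent-2-en-1-one
Product: 3 methyl 2-(1-hydroxy-3-methylcyclopent-2-en-1-yl)-2-methylpropanoate (racemic)
Conditions: LiN(i-Pr)2 (LDA), THF, −78 °C; CeCl3, −78 °C; then 2; AcOH quench at −78 °C
Reagents that add atoms: none
Why: Kinetic 1,2-aldol addition of an ester enolate to a β,β-disubstituted enone forms C5–C6, with the cerium enolate curbing enolisation of 2 and the cold quench preventing retro-aldol, and the new carbinol centre is racemic and is erased in step 10.

Step 2
Reactants: 3 aldol adduct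
Product: 4 methyl 2-methyl-2-(R6)propanoate (racemic)
Conditions: Et3SiOTf, 2,6-lutidine, CH2Cl2, −78 → 0 °C
Reagents that add atoms: triethylsilyl triflate, CC[Si](CC)(CC)OS(=O)(=O)C(F)(F)F
Why: Silyl triflate silylation of the hindered tertiary allylic alcohol under lutidine buffering removes the retro-aldol pathway and keeps the future diene masked through the basic and organometallic steps that follow.

Step 3
Reactants: 4 silyl ether ester
Product: 5 2-methyl-2-(R6)propanal (racemic; CHO = C4)
Conditions: i-Bu2AlH, CH2Cl2, −78 °C; aq. potassium sodium tartrate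
Reagents that add atoms: none
Why: Partial ester reduction with i-Bu2AlH stops at the aluminium hemiacetal at low temperature, which the neopentyl surroundings stabilise, and the aldehyde is released only on work-up.

Step 4
Reactants: 5 aldehyde; 6 allenylboronic acid pinacol ester
Product: 9 (3S,4R)-anti-diol H2C=CH–C3H(OH)–C4H(OH)–C5Me2–R6, via borylallylborane 7 (not isolated), via boronate adduct 8 (not isolated)
Conditions: 6, (−)-Ipc2BH, Et2O, 0 °C; 5, −78 °C; then NaOH, H2O2, 0 °C → rt
Reagents that add atoms: hydrogen peroxide, OO; (−)-diisopinocampheylborane, B([C@@H]1C[C@@H]2C[C@H]([C@H]1C)C2(C)C)[C@@H]3C[C@@H]4C[C@H]([C@H]3C)C4(C)C (its boron and terpene groups stay only in 7 and 8)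
Why: Hydroboration of the allene gives the thermodynamic E γ-boryl allylborane, whose Brown-type allylboration through a chair transition state forms C3–C4 anti with the isopinocampheyl groups directing attack to the Si face of the aldehyde (C4 R), and oxidation of the C3–B bond with retention gives C3 S.

Step 5
Reactants: 9 anti-diol; 10 methyl acrylate
Product: 11 methyl (2E,4S,5R)-4,5-dihydroxy-6-methyl-6-(R6)hept-2-enoate (C15O2Me–C1H=C2H–C3–C4)
Conditions: second-generation Hoveyda–Grubbs catalyst (H2IMes)Cl2Ru=CH(2-i-PrO-C6H4) (cat.), 1,4-benzoquinone (cat.), CH2Cl2, 40 °C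
Reagents that add atoms: none
Why: Olefin cross-metathesis between a terminal allylic alcohol and an acrylate is selective for the E enoate, brings in C1 and C15, and leaves the hindered trisubstituted ring alkene untouched.

Step 6
Reactants: 11 dihydroxy enoate
Product: 13 (5S)-5-[(1R)-1-hydroxy-2-methyl-2-(R6)propyl]dihydrofuran-2(3H)-one (γ-lactone C15–O3 with O4–H free), via dihydroxy ester 12 (not isolated)
Conditions: H2 (1 atm), RhCl(PPh3)3 (cat.), toluene, rt; then DBU (cat.), rt
Reagents that add atoms: none
Why: Homogeneous hydrogenation with RhCl(PPh3)3 saturates the disubstituted enoate but not the trisubstituted ring alkene, and the γ-hydroxy ester then closes by 5-exo-trig transesterification on O3 rather than on the neopentyl O4, so the two hydroxyls are told apart without a selective protection.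

Step 7
Reactants: 13 hydroxy lactone
Product: 14 O4-benzyloxymethyl (BOM) ether of 13
Conditions: BOMCl, i-Pr2NEt, Bu4NI (cat.), ClCH2CH2Cl, 50 °C
Reagents that add atoms: benzyl chloromethyl ether, ClCOCc1ccccc1
Why: Alkylation of the only free hydroxyl with an α-chloro ether under amine base tolerates the lactone and the silyl ether, and the resulting acetal ether survives base, heat, hydride and acylation and leaves by neutral hydrogenolysis.

Step 8
Reactants: 14 BOM ether lactone; 15 ethyl formate
Product: 16 3-(hydroxymethylidene) derivative of 14 (C9 attached to C1)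
Conditions: LiN(i-Pr)2, THF, −78 °C; 15, −78 → −20 °C; AcOH quench
Reagents that add atoms: none
Why: Crossed Claisen formylation of the lactone enolate with a formate ester introduces C9 at C1 and is driven by formation of the stabilised enolate of the product.

Step 9
Reactants: 16 hydroxymethylene lactone
Product: 17 (3Z,5S)-3-[(tosyloxy)methylidene] lactone (OTs cis to the lactone carbonyl C15)
Conditions: TsCl, TMEDA, LiCl, EtOAc, 0 °C
Reagents that add atoms: p-toluenesulfonyl chloride, Cc1ccc(cc1)S(=O)(=O)Cl
Why: In this chelation-controlled enol tosylation lithium holds the enolate oxygen and the lactone carbonyl oxygen on the same side while the amine-activated sulfonyl chloride traps it, which gives the Z enol tosylate and puts the leaving group for step 12 in place.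

Step 10
Reactants: 17 Z enol tosylate
Product: 18 (3Z,5S)-5-[(1R)-1-(benzyloxymethoxy)-2-methyl-2-(3-methylcyclopenta-1,3-dien-1-yl)propyl]-3-[(tosyloxy)methylidene]dihydrofuran-2(3H)-one
Conditions: TsOH·H2O (cat.), CH2Cl2, 0 °C → rt; filtration through basic alumina
Reagents that add atoms: none
Why: Acid-catalysed ionisation of the tertiary allylic silyl ether to a doubly tertiary allyl cation and loss of a ring proton (E1 elimination, the standard entry to substituted cyclopentadienes from cyclopentenone adducts) erases the C6 stereocentre and gives the diene as interconverting tautomers.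

Step 11
Reactants: 18 cyclopentadiene with tethered Z enol tosylate lactone
Product: 19 tetracyclic adduct: bicyclo[2.2.1]hept-2-ene (bridgeheads C6 and C8, bridge C7, C10=C11 with CH3 on C10) fused to ring A along C1–C6; C15(=O)–O3 lactone bridging C1 and C3; C15 exo (syn to C7), C2 endo, OTs exo on C9, OBOM equatorial on C4
Conditions: toluene (5 mM), BHT, solid K2CO3, 130 °C, sealed tube
Reagents that add atoms: none
Why: Thermal, concerted and suprafacial but asynchronous [4+2] cycloaddition of the kind known for 1-tethered cyclopentadienes that are replenished by 1,5-hydrogen shifts: the unsubstituted and most nucleophilic diene terminus C8 (remote from the C6 alkyl group, adjacent to the C10 methyl) bonds to the electrophilic β-carbon C9 ahead of the crowded C1–C6 bond, whereas the tautomer with CH3 on the reacting terminus would have to join C9 to a fully substituted carbon and the 2-tethered tautomer cannot reach. Ring A closes as a six-membered carbocycle by the C1–C6 bond through the four-atom tether C2–C5 (tether on the diene terminus, helped by the C5 gem-dimethyl group and by C2 and C3 being held in the lactone), and in the same event the bicyclo[2.2.1]heptene closes as the cyclohexene C6–C11=C10–C8–C9–C1 spanned by C7. C1 is controlled by C3: the three-atom bridge C4–C5–C6 can only span one face of the five-membered lactone, so C6 adds cis to C4 and C15 and O3 end up 1,3-cis on ring A. C9 follows from the Z geometry, which is carried over suprafacially and puts OTs cis to C15. C6 and C8 follow from the carbonyl-exo, C2-endo approach, the documented preference of s-cis-locked α-alkylidene lactones towards cyclopentadiene, because the sp3 carbon C2 then avoids the C7 methylene and the bulky sulfonate points into the open exo sector. The step thus needs only this exo/endo choice and the choice of tautomer, since facial selectivity is taken out of play by the lactone.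

Step 12
Reactants: 19 adduct
Product: 20 nortricyclanol lactone (C9–C10 closed, C11–OH on the face syn to C7, lactone and OBOM unchanged)
Conditions: 1,4-dioxane–H2O, NaHCO3, 90 °C
Reagents that add atoms: water, O
Why: In this solvolysis of an exo-norbornenyl sulfonate with homoallyl to cyclopropylcarbinyl participation, the C10=C11 π bond expels the exo tosylate from the endo side and forms C9–C10 with inversion at C9, and water captures the cation at C11 from the open face syn to C7, opposite to the new bond and away from C2, while the lactone keeps O15 and O3 from interfering.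

Step 13
Reactants: 20 nortricyclanol lactone
Product: 21 triol (C15H2OH, axial C3–OH, C11–OH; O4-BOM)
Conditions: LiAlH4, THF, 0 °C → reflux
Reagents that add atoms: none
Why: Hydride reduction of the lactone opens the bridge to the primary C15 and the secondary C3 alcohol without touching any stereocentre, the acetal ether or the cyclopropane.

Step 14
Reactants: 21 triol
Product: 22 C15, C3, C11 triacetate with O4-BOM
Conditions: Ac2O, DMAP, pyridine, 40 °C
Reagents that add atoms: acetic anhydride, CC(=O)OC(C)=O
Why: DMAP-catalysed acylation esterifies the three free hydroxyls under basic conditions that do not ionise the cyclopropylcarbinyl position, with O4 blocked.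

Step 15
Reactants: 22 triacetate BOM ether
Product: 23 target CNP0197219.1
Conditions: H2 (1 atm), Pd(OH)2/C, EtOAc, rt
Reagents that add atoms: none
Why: Hydrogenolysis of the benzyl C–O bond leaves a hemiacetal that loses formaldehyde and frees O4–H under neutral conditions, which avoids acetyl migration from O3 and ionisation at C11, and the saturated cage offers nothing else to reduce.

Compound list
1 | methyl isobutyrate | COC(=O)C(C)C | starting material
2 | 3-methylcyclopent-2-en-1-one | CC1=CC(=O)CC1 | starting material
3 | methyl 2-(1-hydroxy-3-methylcyclopent-2-en-1-yl)-2-methylpropanoate | COC(=O)C(C)(C)C1(O)CCC(C)=C1 | intermediate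
4 | methyl 2-methyl-2-[3-methyl-1-(triethylsilyloxy)cyclopent-2-en-1-yl]propanoate | COC(=O)C(C)(C)C1(O[Si](CC)(CC)CC)CCC(C)=C1 | intermediate
5 | 2-methyl-2-[3-methyl-1-(triethylsilyloxy)cyclopent-2-en-1-yl]propanal | O=CC(C)(C)C1(O[Si](CC)(CC)CC)CCC(C)=C1 | intermediate
6 | allenylboronic acid pinacol ester | C=C=CB1OC(C)(C)C(C)(C)O1 | starting material
7 | (E)-[3-(pinacolatoboryl)allyl]bis(isopinocampheyl)borane | B(C/C=C/B1OC(C)(C)C(C)(C)O1)([C@@H]2C[C@@H]3C[C@H]([C@H]2C)C3(C)C)[C@@H]4C[C@@H]5C[C@H]([C@H]4C)C5(C)C | intermediate (not isolated)
8 | anti adduct, O4-bis(isopinocampheyl)borinate and C3 pinacol boronate | C=C[C@H](B1OC(C)(C)C(C)(C)O1)[C@H](OB([C@@H]2C[C@@H]3C[C@H]([C@H]2C)C3(C)C)[C@@H]4C[C@@H]5C[C@H]([C@H]4C)C5(C)C)C(C)(C)C6(O[Si](CC)(CC)CC)CCC(C)=C6 | intermediate (not isolated)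
9 | (3R,4S)-2-methyl-2-[3-methyl-1-(triethylsilyloxy)cyclopent-2-en-1-yl]hex-5-ene-3,4-diol (target locants C4 R, C3 S) | C=C[C@H](O)[C@H](O)C(C)(C)C1(O[Si](CC)(CC)CC)CCC(C)=C1 | intermediate
10 | methyl acrylate | COC(=O)C=C | starting material
11 | methyl (2E,4S,5R)-4,5-dihydroxy-6-methyl-6-[3-methyl-1-(triethylsilyloxy)cyclopent-2-en-1-yl]hept-2-enoate | COC(=O)/C=C/[C@H](O)[C@H](O)C(C)(C)C1(O[Si](CC)(CC)CC)CCC(C)=C1 | intermediate
12 | methyl (4S,5R)-4,5-dihydroxy-6-methyl-6-[3-methyl-1-(triethylsilyloxy)cyclopent-2-en-1-yl]heptanoate | COC(=O)CC[C@H](O)[C@H](O)C(C)(C)C1(O[Si](CC)(CC)CC)CCC(C)=C1 | intermediate (not isolated)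
13 | (5S)-5-{(1R)-1-hydroxy-2-methyl-2-[3-methyl-1-(triethylsilyloxy)cyclopent-2-en-1-yl]propyl}dihydrofuran-2(3H)-one | O=C1CC[C@@H]([C@H](O)C(C)(C)C2(O[Si](CC)(CC)CC)CCC(C)=C2)O1 | intermediate
14 | O4-benzyloxymethyl ether of 13 | O=C1CC[C@@H]([C@H](OCOCc3ccccc3)C(C)(C)C2(O[Si](CC)(CC)CC)CCC(C)=C2)O1 | intermediate
15 | ethyl formate | CCOC=O | starting material
16 | 3-(hydroxymethylidene) lactone | OC=C1C[C@@H]([C@H](OCOCc3ccccc3)C(C)(C)C2(O[Si](CC)(CC)CC)CCC(C)=C2)OC1=O | intermediate
17 | (3Z)-3-[(tosyloxy)methylidene] lactone, diene still masked | Cc4ccc(cc4)S(=O)(=O)O/C=C1/C[C@@H]([C@H](OCOCc3ccccc3)C(C)(C)C2(O[Si](CC)(CC)CC)CCC(C)=C2)OC1=O | intermediate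
18 | cyclopentadiene tethered to the Z enol tosylate lactone (Diels–Alder precursor) | Cc4ccc(cc4)S(=O)(=O)O/C=C1/C[C@@H]([C@H](OCOCc3ccccc3)C(C)(C)C2=CC(C)=CC2)OC1=O | intermediate
19 | Diels–Alder adduct: norbornene, ring A, bridging lactone, exo-C9 tosylate | O=C1O[C@H]2C[C@@]13[C@@H](OS(=O)(=O)c4ccc(C)cc4)[C@H]5C[C@@]3(C=C5C)C(C)(C)[C@H]2OCOCc6ccccc6 | intermediate
20 | nortricyclanol lactone (C11–OH syn to C7) | O=C1O[C@H]2C[C@@]13[C@H]4[C@H]5C[C@@]3([C@H](O)[C@@]45C)C(C)(C)[C@H]2OCOCc6ccccc6 | intermediate
21 | C15, C3, C11 triol, O4-BOM | OC[C@]12C[C@H](O)[C@H](OCOCc4ccccc4)C(C)(C)[C@]13C[C@@H]1[C@H]2[C@]1(C)[C@H]3O | intermediate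
22 | C15, C3, C11 triacetate, O4-BOM | CC(=O)OC[C@]12C[C@H](OC(C)=O)[C@H](OCOCc4ccccc4)C(C)(C)[C@]13C[C@@H]1[C@H]2[C@]1(C)[C@H]3OC(C)=O | intermediate
23 | CNP0197219.1 | CC(=O)OC[C@]12C[C@H](OC(C)=O)[C@H](O)C(C)(C)[C@]13C[C@@H]1[C@H]2[C@]1(C)[C@H]3OC(C)=O | target

Total step count: 15. Longest linear sequence: 15 steps (1 and 2 to 23).

Steps most likely to fail

1. Step 11.
- **What may go wrong:** the carbonyl-endo approach competes, cycloaddition leaks through the tautomer that carries CH3 on the reacting terminus, or the cycloaddition is too slow to outrun dimerisation of the diene.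
- **Fallback:** it sets out from 17 and comes back at 20. It replaces the sulfonate by a second activating group and closes the cyclopropane without a cation. PhSO2Na in DMF at rt exchanges the tosylate by addition–elimination and should give the E vinyl sulfone F1, whatever the geometry of the starting material. TsOH as in step 10 unmasks the sulfonyl cyclopentadiene F2. Its doubly activated alkene should cyclise at 60–80 °C in toluene. With the sulfonyl group cis to C2, the carbonyl-exo approach shows only C=O and H to the C7 methylene, which leads to the endo-sulfonyl adduct F3. m-CPBA in CH2Cl2 epoxidises C10=C11 from the exo face to the epoxy sulfone F4, so the C11–O bond is set with the right configuration. LiN(i-Pr)2 in THF removes the C9 proton, and the sulfonyl carbanion opens the epoxide at C10 from the endo side (3-exo-tet closure of a γ,δ-epoxy sulfone to a cyclopropane). This is independent of the C9 configuration and gives the sulfonyl nortricyclanol F5. Na/Hg with Na2HPO4 in MeOH removes the sulfonyl group and gives 20.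

2. Step 9.
- **What may go wrong:** sulfonylation runs through the non-chelated enolate, or the Z alkene isomerises later, so the alkene geometry is poorly controlled.
- **Fallback:** it sets out from 16 and comes back at 21. It uses the geometry that non-chelating conditions favour. TsCl, N-methylimidazole and Et3N in CH2Cl2 should give the E enol tosylate F6. TsOH gives the E cyclopentadiene F7. Heating as in step 11 gives the endo-tosylate adduct F8, in which the carbonyl-exo approach is reinforced because the sulfonate now travels with C2. An endo leaving group cannot be pushed out by the π bond, so the retarding carbonyl is removed first with LiBH4 in THF to give the endo-tosylate diol F9. Ionisation is then run unassisted in a strongly ionising, weakly nucleophilic medium (HFIP–H2O, 2,6-lutidine, 80 °C). The C9 cation is captured by C10=C11 after ionisation and merges into the same cyclopropylcarbinyl cation, which water traps at C11 to give 21.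

3. Step 12.
- **What may go wrong:** the carbonyl group on C1 holds back ionisation, so the heating needed brings loss of the acetal ether or hydrolytic opening of the lactone before C9–C10 has formed.
- **Fallback:** it sets out from 19 and comes back at 21. It changes the oxidation level before the ionisation. LiBH4 in THF with a little MeOH (0 °C → rt) reduces the lactone but not the hindered sulfonate and gives the exo-tosylate diol F10. Its C1 substituent is now a hydroxymethyl group, so π-assisted solvolysis should proceed in acetone–H2O with NaHCO3 at about 50 °C. Closure of an oxetane or fragmentation from the C15 hydroxyl is disfavoured because C15 and OTs are syn on C1–C9. The product is 21, and step 13 is no longer needed.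

Further compounds
F1 | step 11 | (3E)-3-[(phenylsulfonyl)methylidene] lactone, diene masked | O=S(=O)(c4ccccc4)/C=C1\C[C@@H]([C@H](OCOCc3ccccc3)C(C)(C)C2(O[Si](CC)(CC)CC)CCC(C)=C2)OC1=O
F2 | step 11 | cyclopentadiene tethered to the E vinyl sulfone lactone | O=S(=O)(c4ccccc4)/C=C1\C[C@@H]([C@H](OCOCc3ccccc3)C(C)(C)C2=CC(C)=CC2)OC1=O
F3 | step 11 | Diels–Alder adduct with endo-C9 phenylsulfonyl group | O=C1O[C@H]2C[C@@]13[C@H](S(=O)(=O)c4ccccc4)[C@H]5C[C@@]3(C=C5C)C(C)(C)[C@H]2OCOCc6ccccc6
F4 | step 11 | exo-C10,C11 epoxide of F3 | O=C1O[C@H]2C[C@@]13[C@H](S(=O)(=O)c4ccccc4)[C@H]5C[C@@]3([C@@H]7O[C@]57C)C(C)(C)[C@H]2OCOCc6ccccc6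
F5 | step 11 | C9-phenylsulfonyl nortricyclanol lactone | O=C1O[C@H]2C[C@@]13[C@@]4(S(=O)(=O)c7ccccc7)[C@H]5C[C@@]3([C@H](O)[C@@]45C)C(C)(C)[C@H]2OCOCc6ccccc6
F6 | step 9 | (3E)-3-[(tosyloxy)methylidene] lactone, diene masked | Cc4ccc(cc4)S(=O)(=O)O/C=C1\C[C@@H]([C@H](OCOCc3ccccc3)C(C)(C)C2(O[Si](CC)(CC)CC)CCC(C)=C2)OC1=O
F7 | step 9 | cyclopentadiene tethered to the E enol tosylate lactone | Cc4ccc(cc4)S(=O)(=O)O/C=C1\C[C@@H]([C@H](OCOCc3ccccc3)C(C)(C)C2=CC(C)=CC2)OC1=O
F8 | step 9 | Diels–Alder adduct with endo-C9 tosylate | O=C1O[C@H]2C[C@@]13[C@H](OS(=O)(=O)c4ccc(C)cc4)[C@H]5C[C@@]3(C=C5C)C(C)(C)[C@H]2OCOCc6ccccc6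
F9 | step 9 | C15, C3 diol with endo-C9 tosylate | OC[C@]12C[C@H](O)[C@H](OCOCc4ccccc4)C(C)(C)[C@]13C[C@H]([C@H]2OS(=O)(=O)c5ccc(C)cc5)C(C)=C3
F10 | step 12 | C15, C3 diol with exo-C9 tosylate | OC[C@]12C[C@H](O)[C@H](OCOCc4ccccc4)C(C)(C)[C@]13C[C@H]([C@@H]2OS(=O)(=O)c5ccc(C)cc5)C(C)=C3
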